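The readings are simulated with made-up constants; noise was put on by code.

The percent of the charge is a handy unit, and it tempts you to a bench rule: at one temperature, a plateau in percent carries over to the next flask.

| setting | beta | zeta | north-west | east | south-east |
|---|---|---|---|---|---|
| starting material | 0.50 M | 0.50 M | 1.0 M | 1.0 M | 1.0 M |
| solid partner | 2 equiv | 2 equiv | 2.00 equiv | 2.00 equiv | 2.00 equiv |
| capture agent | 1 M | 1 M | 1.00 M | 1.00 M | 1.00 M |
| temperature | 20 °C | 45 °C | 45 °C | 65 °C | 25 °C |
| remark | run made earlier | run made earlier |  |  |  |
| time |  |  | 2.5 d | 2.5 d | 2.5 d |

- beta (time / d: target / %): 0.625: 9; 0.833: 12; 1.25: 15; 2.00: 20; 3.00: 23; 4.00: 23; 8.00: 22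
- zeta (time / h: target / %): 4.00: 30; 6.00: 33; 8.00: 30; 15.0: 35; 20.0: 35; 30.0: 35; 50.0: 33

(standard deviation of a reading: 1.5 percentage points)

- as a solid, counted per litre of solution: solid partner
- the earlier runs were read with a standard deviation of 1.5 percentage points
- steps that have been proposed: starting material -> open intermediate; fresh partner + open intermediate -> target; solid partner <-> fresh partner; target <-> isomer of the product; open intermediate + capture agent -> trapped intermediate
- at the start none of the solid partner is in solution

1. the flask that comes out highest in amount of target, in percent of the starting material charged, or "all alike" when all lie within 1.5 percentage points (north-west / east / south-east / all alike)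
2. target at the end, in percent of the starting material charged, north-west
3. target at the end, in percent of the starting material charged, east
4. target at the end, in percent of the starting material charged, south-east

The zeta run stands near 35% and the beta run near 23%, so the rule gives north-west, at 45 °C like zeta, 35%. Now find its border. Take it that whatever does not become target ends as trapped intermediate, taking one capture agent each. The zeta run then spends 32.5% of its capture agent and north-west 65.0%, twice as much, because starting material per capture agent rises from 0.500 to 1.00. So north-west lies past the border of the rule.

Let c be the mean fraction of its charge of capture agent left, and suppose the share reaching target is s/(s+c). The zeta run, with c taken midway between its start and its end, has c = 0.838, which gives s = 0.451, a reading with the scatter of that run. This s is the tie level, a kind of selectivity factor: at one temperature, with one charge of capture agent and one level of fresh partner, the mean fraction of capture agent at which open intermediate splits evenly between target and trapped intermediate. The beta run gives 0.241, lower than at 45 °C.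

Now iterate for north-west. Starting from 35%, c is 0.675, so the share is 40.1%. Put that back: c becomes 0.700 and the share 39.2%, the figure this reckoning commits to for north-west.

The forecast gives north-west 37.5% (33% to 42%), east 41% (30% to 50%) and south-east 29.5% (25% to 34%), and it names east: “East probably stays highest, narrowly.” The reckoned north-west figure stands 1.7 percentage points above the forecast's value.

The flask that comes out highest is north-west, with 38.6%, against 33.7% in east and 29.4% in south-east.

starting material → open intermediate (k = 0.240 h⁻¹, Ea = 99.0 kJ mol⁻¹); fresh partner + open intermediate → target (k = 0.0710 L mol⁻¹ h⁻¹, Ea = 86.0 kJ mol⁻¹); solid partner ⇌ fresh partner, rate k3*(cs3 - [fresh partner]) while solid is left; crystals form when [fresh partner] > cs3 (solubility = 0.430 M, k = 2.50 h⁻¹); target ⇌ isomer of the product (K = 0.350, k = 0.0560 h⁻¹, Ea = 89.0 kJ mol⁻¹, ΔH = −44.0 kJ mol⁻¹); open intermediate + capture agent → trapped intermediate (k = 0.0660 L mol⁻¹ h⁻¹, Ea = 75.0 kJ mol⁻¹); (constants at 25 °C) With 43% of the capture agent left in north-west, c is 0.715 and the tie level gives 38.7%. East, read backwards, has a tie level of 0.343, below that of zeta. In south-east, target and isomer of the product relax by that step alone, both ways together, with a half-life of 0.134 d, shorter than the 2.5 d allowed, and 10.1% of isomer stands at the end. South-east's own tie level, reckoned the same way, is 0.295; it gives 24.3% for a neighbour flask, like south-east but with 0.25 M of starting material and with 83.5% of its capture agent left at the end, and that neighbour holds 24.6% of target.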